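## Structural features

The target is a 2-aryl-4H-chromen-4-one: benzene ring A is fused to the γ-pyrone ring C (O1, C2, C3, C4, C4a, C8a), and ring B is attached through the C2–C1' bond. Ring A carries three contiguous oxygens (5-OH, 6-OMe, 7-OMe) and one hydrogen at C8. Ring B carries 2'-, 3'- and 4'-OMe and 6'-OH, so both positions ortho to C1' are substituted; the C2–C1' bond is crowded, and a carbonyl at C2 in any open-chain precursor is hindered. The molecule has no stereocentre, so every selectivity problem is regiochemical. The fragile elements are the two free phenols among five methyl ethers, the electron-rich rings, and the pyrone C2=C3 bond, which must survive the final deprotection. The 5-OH is hydrogen-bonded to the C4 carbonyl; the 6'-OH is para to a methoxy group and can be oxidised or can add to the carbonyls of a ring-opened precursor. The real difficulty is to place the 5,6,7-trioxygenation with C8 free, and not the 7,8- or 5,7,8-patterns that acid-mediated closures tend to give, while leaving exactly O5 and O6' unmethylated. The key step uses the fact that O5 and O6 form a latent catechol: in the ortho-quinone of a 5,6-dihydroxy ring A, C8a is the β-carbon of both the C5(=O)–C4a=C8a and the C4(=O)–C4a=C8a enones, so the enol oxygen on C2 can be joined to C8a (bond O1–C8a) by conjugate addition.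

## Logic of the disconnections

14 to 13: the O6'–CH2Ph bond is cut. A free 6'-phenol could attack the diketone carbonyls, be alkylated in the methylation, or be oxidised as a para-alkoxyphenol. Carrying it as a benzyl ether to the last step makes ring B inert in every earlier compound. The forward cleavage must spare C2=C3, the chelated 5-OH and five methyl ethers, which points to neutral hydrogenolysis.

13 to 12: the O6–CH3 bond is cut. This exposes the 5,6-diol that the quinone logic needs. The forward step must methylate O6 and not O5 with one equivalent of reagent; the O5–H···O=C4 hydrogen bond is relied on for that.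

12 to 9 (through 11 and 10): the O1–C8a bond is cut. The 5,6-diol is the reduced form of an ortho-quinone in which C8a is doubly activated, so O1 can be introduced as a nucleophile at a carbon that carries no oxygen in the precursor. Ring C disappears and the problem becomes an open-chain diaryl 1,3-diketone on a simple 1,2,3-trioxygenated arene. The forward step needs a neutral, acid-free, near-stoichiometric oxidation, because acid would close the ring through the C5 oxygen and excess oxidant would attack the product catechol.

9 to 6 and 7 (through 8): the C2–C3 bond, between the ring B carbonyl carbon and the central methylene, is cut. This is the convergent cut into two arenes of similar size. The methyl ketone is placed on the catechol ring because that piece is then a catalogue compound whose hydroxyls can travel as lithium phenoxides, so the catechol is never protected. The forward step must acylate carbon and not oxygen and must keep 9 away from acid and air.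

6 to 5 to 4: the C–Cl bond and then one C–O bond of the carboxyl group are removed, which is an adjustment of oxidation level only. The aldehyde is the level that a formylation delivers. The oxidation must not chlorinate the one unsubstituted ring position.

4 to 3: the O–CH2Ph bond is cut. The forward alkylation has only one hydroxyl to address, although it is chelated to the aldehyde.

3 to 1 (through 2): the C1'–CHO bond, which is the future C1'–C2 bond, is cut. 1 already holds all four ring B oxygens; its two positions ortho to the hydroxyl are equivalent and the para position is blocked. The ring B pattern is therefore fixed by symmetry, and the forward formylation only has to tolerate a crowded site.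

## Other disconnections considered

Alternative 1: The cut is the C4a–C8a bond of ring A. It unravels the arene into a chain of alternating carbonyls, masked as the 4-pyranone ester A2 (methyl {6-[2-(2-benzyloxy-4,5,6-trimethoxyphenyl)-2-oxoethyl]-3-methoxy-4-oxo-4H-pyran-2-yl}acetate).
- Forward step: hydroxide would open the pyranone of A2 to a triketo ester enolate, and the carbanion at C4a would attack the ester carbon C8a in a Claisen condensation. Ring A would appear as the acylphloroglucinol A1 (1-[2-(benzyloxy)-4,5,6-trimethoxyphenyl]-3-(2,4,6-trihydroxy-3-methoxyphenyl)propane-1,3-dione).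
- In favour: the step is redox-neutral, needs no metal and follows a folding mode well known from biomimetic polyketide work. On precedent and on redox economy it is the better plan. It also builds a whole carbocycle, where the chosen plan makes one C–O bond on a purchased ring.
- Against: the chain can also fold by aldol attack on a ketone, and the choice depends on base and counter-ion. A1 has two hydroxyls ortho to the acyl group, so the later dehydrative closure of ring C can occur on either side and does not fix the 6-methoxy against the 8-methoxy pattern. In the chosen plan the quinone dictates the position of O1.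
- Equal point: A1 needs a methylation at O7 in the presence of O5, the same chelation-type selectivity as step 7. The benzyl ether is needed in both plans.
- Step economy: A2, with its ring methoxy group and two different side chains, would be expected to cost six or more steps, and ring closure, methylation and debenzylation follow A1. The sequence should be clearly longer than eight steps.

Alternative 2: Three bonds of ring B are cut at once (C2'–C3', C1'–C6', C5'–C6'). The pieces are the chromonyl ynol ether A3 (5,6,7-trimethoxy-2-(methoxyethynyl)-4H-chromen-4-one), the alkenyl carbene complex A4, (CO)5Cr=C(OMe)C(OMe)=CH2, and one carbonyl ligand.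
- Forward step: in a Dötz benzannulation the alkyne of A3 would insert into the Cr=C bond of A4, CO would insert, and the dienyl ketene would close. After loss of chromium, ring B would appear as the free 6'-phenol A5 (6'-hydroxy-5,6,7,2',3',4'-hexamethoxyflavone).
- In favour: the pentasubstituted ring B is made in one operation, and the 6'-oxygen arrives free and already distinguished from the methoxy groups. On protecting-group economy this is better than the chosen plan. Only one step would remain after A5 (chelation-controlled cleavage of the 5-methyl ether), against two after 12.
- Against: the usual regiochemistry places the larger alkyne substituent next to the new hydroxyl, which is what is needed. However, A3 is a push–pull alkyne whose electronic bias may oppose the steric one, and electron-poor alkynes tend to give cyclobutenones, furans or indenes. A3 is also a Michael acceptor and a labile ynol ether, A4 is a sensitive α-alkoxyvinyl carbene, and chromium is stoichiometric.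
- Comparison: the reaction class is well established but not for an alkyne of this kind, so the uncertainty is comparable with that of the chosen key step and neither plan is ahead. The alternative builds a carbocycle with three C–C bonds; the chosen plan builds a heterocycle with one C–O bond. The short end-game is offset by the several steps that A3 and A4 would each need, so no saving over eight steps is expected.

Alternative 3: Ring C is cut at C4a–C4, C4–C3 and O1–C2. The pieces are the iodophenol A6 (2-iodo-3,4,5-trimethoxyphenol), carbon monoxide and the ring B alkyne A7 (1-(benzyloxy)-2-ethynyl-3,4,5-trimethoxybenzene).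
- Forward step: oxidative addition of A6 to zerovalent palladium formed from PdCl2(PPh3)2, CO insertion, coupling with A7 and amine-promoted 6-endo-dig addition of the phenol to the alkynone would give A8 (6'-(benzyloxy)-5,6,7,2',3',4'-hexamethoxyflavone).
- In favour: it is a catalytic, three-component, one-flask construction of the pyrone. Both pieces are close to 1 (A6 by iodination of 1, A7 by homologation of 4), and the reaction class is well documented for flavones. The route could finish in about six steps if one Lewis acid treatment removes both the 5-methyl and the benzyl group. On precedent and on step count it is the better plan.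
- Against: the C–I bond of A6 lies between a hydroxyl and a methoxy group on a very electron-rich ring, and A7 is doubly ortho-substituted. Oxidative addition and CO insertion may be slow enough for direct, non-carbonylative coupling to a benzofuran to compete. The cyclisation can also take the 5-exo-dig course to the aurone skeleton. The 5-hydroxyl must be recovered at the end by selective demethylation of a hexamethoxy compound, with the 6-methoxy group at risk.
- Comparison: both plans close ring C, the alternative with three bonds and the chosen plan with one. The chosen plan obtains the 5-OH/6-OMe distinction from the catechol logic itself and avoids carbon monoxide and the late Lewis acid step, but its key step has no direct precedent.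

Key step: step 6

Remarks on the chemistry:
- Assumption: 1-(2,3-dihydroxy-4-methoxyphenyl)ethanone (7) is taken as a catalogue compound, supplied as a hydrate and dried azeotropically with toluene before step 5.
- Check of structures: 9, 12 and 14 map onto one another atom for atom. The ring A carbon bearing the diketone becomes C4a, its two hydroxylated neighbours C5 and C6, the methoxylated carbon C7, and the unsubstituted carbons C8 and C8a. No connectivity needs correcting.
- Correction of reasoning: in quinone 10 the 7-methoxy group sits on C7, the α-carbon of the C6(=O)–C7=C8 enone, so it does not make the C6 carbonyl a vinylogous ester. It makes C7=C8 an enol ether whose β-carbon, C8, is electron-rich and a poor acceptor. Through C7=C8–C8a=C4a it is a doubly vinylogous donor to the C5 and C4 carbonyls.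
- Wrong-way closure: attack of the C5 hydroxyl on C2 would give the 8-hydroxy-7-methoxy isomer.
- Design of the precursor: the structure of 9 is kept. It is reached with the catechol unprotected, from the catechol ketone and the ring B acid chloride, so no silyl groups and no fluoride or acid deprotection touch the catechol diketone before the oxidation.
- Stereochemistry: no isolated compound has a stereocentre; only the transient 11 has one, at C8a, and it is racemic.

## Steps

Step 1
Reactants: 1 3,4,5-trimethoxyphenol
Product: 3 6-hydroxy-2,3,4-trimethoxybenzaldehyde, via aryl iminium chloride 2 (not isolated)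
Conditions: POCl3, DMF, 0 °C to rt; then H2O, 50 °C
Reagents that add atoms: N,N-dimethylformamide, CN(C)C=O; water, O
Why: Vilsmeier–Haack formylation: the phenol activates its two ortho positions, which are equivalent by symmetry, and the para position is blocked by a methoxy group, so only one aldehyde can form; the iminium salt 2 is hydrolysed on aqueous work-up.

Step 2
Reactants: 3 6-hydroxy-2,3,4-trimethoxybenzaldehyde
Product: 4 2-(benzyloxy)-4,5,6-trimethoxybenzaldehyde
Conditions: BnBr, K2CO3, DMF, 60 °C
Reagents that add atoms: benzyl bromide, BrCc1ccccc1
Why: Williamson etherification; the phenol is hydrogen-bonded to the aldehyde, hence DMF and gentle heating, and there is no other acidic site.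

Step 3
Reactants: 4 2-(benzyloxy)-4,5,6-trimethoxybenzaldehyde
Product: 5 2-(benzyloxy)-4,5,6-trimethoxybenzoic acid
Conditions: NaClO2, NaH2PO4, 2-methyl-2-butene (excess), t-BuOH/H2O, rt
Reagents that add atoms: sodium chlorite, [Na+].[O-]Cl=O
Why: Pinnick oxidation, which tolerates doubly ortho-substituted, electron-rich aldehydes and benzyl ethers; the excess alkene consumes HOCl before it can chlorinate the one free ring position.

Step 4
Reactants: 5 2-(benzyloxy)-4,5,6-trimethoxybenzoic acid
Product: 6 2-(benzyloxy)-4,5,6-trimethoxybenzoyl chloride
Conditions: (COCl)2, cat. DMF, CH2Cl2, 0 °C to rt; evaporation, toluene azeotrope, used crude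
Reagents that add atoms: oxalyl chloride, O=C(Cl)C(Cl)=O
Why: Acid chloride formation through the chloroiminium catalyst; the by-products are gases, and the benzyl and methyl ethers should withstand the brief exposure to HCl at room temperature.

Step 5
Reactants: 7 1-(2,3-dihydroxy-4-methoxyphenyl)ethanone; 6 2-(benzyloxy)-4,5,6-trimethoxybenzoyl chloride
Product: 9 1-[2-(benzyloxy)-4,5,6-trimethoxyphenyl]-3-(2,3-dihydroxy-4-methoxyphenyl)propane-1,3-dione, via trilithium enolate 8 (not isolated)
Conditions: 7, LiN(SiMe3)2 (4.2 equiv), THF, −78 to −10 °C, Ar; 6 (1.0 equiv), −78 °C to rt; cold aq. NaH2PO4 quench (pH about 5), degassed solvents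
Reagents that add atoms: none
Why: C-Acylation of the lithium polyanion of an ortho-hydroxyacetophenone with an aroyl chloride, the one-flask equivalent of a Baker–Venkataraman sequence: three equivalents of base form 8, the fourth takes the acidic proton of the diketone as it forms, and the aggregated lithium phenoxides are much poorer nucleophiles than the enolate carbon at low temperature, so the catechol needs no protection. The medium stays basic and oxygen-free and the quench is cold and only weakly acidic, so neither dehydrative ring closure nor aerial oxidation of the catechol is invited.

Step 6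
Reactants: 9 1-[2-(benzyloxy)-4,5,6-trimethoxyphenyl]-3-(2,3-dihydroxy-4-methoxyphenyl)propane-1,3-dione
Product: 12 6'-(benzyloxy)-5,6-dihydroxy-7,2',3',4'-tetramethoxyflavone, via ortho-quinone 10 (not isolated), via ring-closed dienone 11 (not isolated)
Conditions: Ag2O (1.1 equiv), Na2SO4, THF (0.01 M), 0 °C to rt, dark, Ar; Celite filtration, aq. Na2S2O4 wash
Reagents that add atoms: none
Why: Proposed new method: Ag2O removes two electrons and two protons from the catechol of 9 to give the 3-acyl-ortho-quinone 10, in which C8a is the β-carbon of both the C5(=O)–C4a=C8a and the C4(=O)–C4a=C8a enones and is the most electrophilic ring position; the enol oxygen on C2 adds there in an intramolecular oxa-Michael reaction (equally an oxa-6π closure of the O=C2–C3=C4–C4a=C8a dienone tautomer), forming O1–C8a and giving 11, which enolises with loss of the C8a hydrogen to restore aromatic ring A in 12. The closest known reaction types are the Ag2O oxidation of 3-acylcatechols to 3-acyl-ortho-quinones that are trapped in situ, the addition of oxygen nucleophiles to quinones generated in the flask, and the oxidative closure of hydroxybenzophenones to xanthones. Ring C closes in the 6-endo-trig mode, since both carbons of the accepting C4a=C8a bond lie inside the new six-membered ring; 1,2-addition to the C5 carbonyl would be a reversible hemiketalisation, whereas the conjugate addition is made irreversible by rearomatisation. No stereocentre results: C8a is tetrahedral only in racemic 11 and planar again in 12. Site selectivity between C8a and C8 is secured because the tether reaches only C8a, C8a is doubly activated, and the 7-methoxy group makes C8 the electron-rich β-carbon of an enol ether. Chemoselectivity against dehydrative attack of the C5 hydroxyl on C2 (which would give the 8-hydroxy-7-methoxy isomer) is secured by the neutral, acid-free, cold medium, by the drying agent, by the doubly ortho-substituted and therefore hindered C2 carbonyl, and by the fact that both ring A oxygens are carbonyls once 10 has formed; the benzyl ether leaves the diketone enol as the only oxygen nucleophile on the ring B side. Over-oxidation of the product catechol is limited by the near-stoichiometric charge of oxidant, the high dilution and the dithionite wash.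

Step 7
Reactants: 12 6'-(benzyloxy)-5,6-dihydroxy-7,2',3',4'-tetramethoxyflavone
Product: 13 6'-(benzyloxy)-5-hydroxy-6,7,2',3',4'-pentamethoxyflavone
Conditions: MeI (1.05 equiv), K2CO3 (1.1 equiv), acetone, rt, Ar
Reagents that add atoms: iodomethane, CI
Why: Williamson methylation under chelation control: the 5-hydroxyl is tied to the C4 carbonyl by a strong hydrogen bond and is the less acidic and less nucleophilic of the two, so one equivalent of base and of MeI should alkylate O6 only, as is usual for 5-hydroxyflavones; argon protects the catecholate from air.

Step 8
Reactants: 13 6'-(benzyloxy)-5-hydroxy-6,7,2',3',4'-pentamethoxyflavone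
Product: 14 5,6'-dihydroxy-6,7,2',3',4'-pentamethoxyflavone
Conditions: H2 (1 atm), 10% Pd/C, EtOAc/MeOH, rt, stopped after one equivalent of H2
Reagents that add atoms: none
Why: Catalytic hydrogenolysis of an aryl benzyl ether under neutral conditions; the C2=C3 bond of a flavone, a vinylogous ester, is reduced much more slowly than the benzylic C–O bond is cleaved, and the methyl ethers and the chelated phenol are inert.

## Compound list

1 | 3,4,5-trimethoxyphenol | COc1cc(O)cc(OC)c1OC | starting material
2 | [(6-hydroxy-2,3,4-trimethoxyphenyl)methylidene]dimethylammonium chloride | COc1cc(O)c(C=[N+](C)C)c(OC)c1OC.[Cl-] | intermediate (not isolated)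
3 | 6-hydroxy-2,3,4-trimethoxybenzaldehyde | COc1cc(O)c(C=O)c(OC)c1OC | intermediate
4 | 2-(benzyloxy)-4,5,6-trimethoxybenzaldehyde | COc1cc(OCc2ccccc2)c(C=O)c(OC)c1OC | intermediate
5 | 2-(benzyloxy)-4,5,6-trimethoxybenzoic acid | COc1cc(OCc2ccccc2)c(C(=O)O)c(OC)c1OC | intermediate
6 | 2-(benzyloxy)-4,5,6-trimethoxybenzoyl chloride | COc1cc(OCc2ccccc2)c(C(=O)Cl)c(OC)c1OC | intermediate
7 | 1-(2,3-dihydroxy-4-methoxyphenyl)ethanone | CC(=O)c1ccc(OC)c(O)c1O | starting material
8 | trilithium 3-methoxy-6-(1-oxidoethenyl)benzene-1,2-diolate | [Li+].[Li+].[Li+].C=C([O-])c1ccc(OC)c([O-])c1[O-] | intermediate (not isolated)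
9 | 1-[2-(benzyloxy)-4,5,6-trimethoxyphenyl]-3-(2,3-dihydroxy-4-methoxyphenyl)propane-1,3-dione | COc1ccc(C(=O)CC(=O)c2c(OCc3ccccc3)cc(OC)c(OC)c2OC)c(O)c1O | intermediate
10 | 3-{3-[2-(benzyloxy)-4,5,6-trimethoxyphenyl]-3-oxopropanoyl}-6-methoxycyclohexa-3,5-diene-1,2-dione | COC1=CC=C(C(=O)CC(=O)c2c(OCc3ccccc3)cc(OC)c(OC)c2OC)C(=O)C1=O | intermediate (not isolated)
11 | 2-[2-(benzyloxy)-4,5,6-trimethoxyphenyl]-5-hydroxy-7-methoxy-8aH-chromene-4,6-dione (racemic at C8a) | COC1=CC2OC(-c3c(OCc4ccccc4)cc(OC)c(OC)c3OC)=CC(=O)C2=C(O)C1=O | intermediate (not isolated)
12 | 6'-(benzyloxy)-5,6-dihydroxy-7,2',3',4'-tetramethoxyflavone; 2-[2-(benzyloxy)-4,5,6-trimethoxyphenyl]-5,6-dihydroxy-7-methoxy-4H-chromen-4-one | COc1cc2oc(-c3c(OCc4ccccc4)cc(OC)c(OC)c3OC)cc(=O)c2c(O)c1O | intermediate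
13 | 6'-(benzyloxy)-5-hydroxy-6,7,2',3',4'-pentamethoxyflavone; 2-[2-(benzyloxy)-4,5,6-trimethoxyphenyl]-5-hydroxy-6,7-dimethoxy-4H-chromen-4-one | COc1cc2oc(-c3c(OCc4ccccc4)cc(OC)c(OC)c3OC)cc(=O)c2c(O)c1OC | intermediate
14 | 5,6'-dihydroxy-6,7,2',3',4'-pentamethoxyflavone; 5-hydroxy-2-(6-hydroxy-2,3,4-trimethoxyphenyl)-6,7-dimethoxy-4H-chromen-4-one | COc1cc(O)c(-c2cc(=O)c3c(O)c(OC)c(OC)cc3o2)c(OC)c1OC | target

## Step count and least certain steps

Total: 8 steps. Longest linear sequence: 8 steps (1 to 14; 7 is purchased).

Step 6 (key step, proposed new method).
- What may go wrong: over-oxidation of the new ring A catechol, which is at least as electron-rich as the precursor and can pass electrons to unreacted quinone or to Ag2O. Intermolecular capture or self-condensation of the quinone, if the neutral enol oxygen closes the ring more slowly than hoped. Dehydrative closure through the C5 oxygen before oxidation, if traces of acid are present.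
- Fallback (known chemistry; sets out from 1 and 6, returns at 14): acetylation of 1 with AcOH and BF3·OEt2 should give 1-(6-hydroxy-2,3,4-trimethoxyphenyl)ethanone F1. Acylation of its lithium dianion (LiN(SiMe3)2, THF) with 6 should give 1-[2-(benzyloxy)-4,5,6-trimethoxyphenyl]-3-(6-hydroxy-2,3,4-trimethoxyphenyl)propane-1,3-dione F2, whose only hydroxyl ortho to the diketone is the correct one. Ordinary acid-catalysed cyclodehydration (TsOH, toluene, 80 °C) should then lead to 6'-(benzyloxy)-5,6,7,2',3',4'-hexamethoxyflavone F3. BCl3 with pentamethylbenzene in CH2Cl2 (−78 to 0 °C) would remove the benzyl group and, under chelation to the C4 carbonyl, the 5-methyl group, arriving at 14. This gives up the quinone logic and accepts a late selective demethylation.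

Step 5.
- What may go wrong: acylation on oxygen in place of carbon, since the 3-phenoxide is not chelated and the hindered acyl chloride slows the desired attack. Partial dehydrative closure or aerial oxidation of the catechol diketone during work-up.
- Fallback (sets out from 7 and 6, returns at 9): silylation of both hydroxyls of 7 (TBSCl, imidazole, DMF) should give 1-{2,3-bis[(tert-butyldimethylsilyl)oxy]-4-methoxyphenyl}ethanone F4. Acylation of its lithium enolate with 6 should give 1-[2-(benzyloxy)-4,5,6-trimethoxyphenyl]-3-{2,3-bis[(tert-butyldimethylsilyl)oxy]-4-methoxyphenyl}propane-1,3-dione F5. Desilylation with acetic-acid-buffered TBAF at 0 °C under argon would return to 9. This costs two more steps, but no free phenoxide is present while the C–C bond is formed.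

Step 7.
- What may go wrong: loss of discrimination between the two hydroxyls (double methylation or some alkylation at O5), and oxidative degradation of the catecholate.
- Fallback (sets out from 12, returns at 14): exhaustive methylation (excess MeI, K2CO3, DMF) would give 6'-(benzyloxy)-5,6,7,2',3',4'-hexamethoxyflavone F6, the same substance as F3. BCl3 with pentamethylbenzene would then cleave the benzyl ether and the chelated 5-methyl ether in one operation to give 14. The selectivity is moved to the demethylation, where peri chelation is a dependable control element.

Step 8.
- What may go wrong: competing saturation of the C2=C3 bond, or slow cleavage of the crowded ether that tempts prolonged exposure to hydrogen.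
- Fallback (sets out from 13, returns at 14, no new compound): non-reductive debenzylation with BCl3 and pentamethylbenzene in CH2Cl2 at −78 °C, in which the benzyl cation is passed to the scavenger. The temperature must stay low, because boron chelation at O5 puts the 6-methoxy group at risk on warming.

## Further compounds

F1 | step 6 | 1-(6-hydroxy-2,3,4-trimethoxyphenyl)ethanone | CC(=O)c1c(O)cc(OC)c(OC)c1OC
F2 | step 6 | 1-[2-(benzyloxy)-4,5,6-trimethoxyphenyl]-3-(6-hydroxy-2,3,4-trimethoxyphenyl)propane-1,3-dione | COc1cc(O)c(C(=O)CC(=O)c2c(OCc3ccccc3)cc(OC)c(OC)c2OC)c(OC)c1OC
F3 | step 6 | 6'-(benzyloxy)-5,6,7,2',3',4'-hexamethoxyflavone | COc1cc2oc(-c3c(OCc4ccccc4)cc(OC)c(OC)c3OC)cc(=O)c2c(OC)c1OC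
F4 | step 5 | 1-{2,3-bis[(tert-butyldimethylsilyl)oxy]-4-methoxyphenyl}ethanone | CC(=O)c1ccc(OC)c(O[Si](C)(C)C(C)(C)C)c1O[Si](C)(C)C(C)(C)C
F5 | step 5 | 1-[2-(benzyloxy)-4,5,6-trimethoxyphenyl]-3-{2,3-bis[(tert-butyldimethylsilyl)oxy]-4-methoxyphenyl}propane-1,3-dione | COc1ccc(C(=O)CC(=O)c2c(OCc3ccccc3)cc(OC)c(OC)c2OC)c(O[Si](C)(C)C(C)(C)C)c1O[Si](C)(C)C(C)(C)C
F6 | step 7 | 6'-(benzyloxy)-5,6,7,2',3',4'-hexamethoxyflavone (same substance as F3) | COc1cc2oc(-c3c(OCc4ccccc4)cc(OC)c(OC)c3OC)cc(=O)c2c(OC)c1OC
F0 | step 8 | none | none
A1 | alternative 1 | 1-[2-(benzyloxy)-4,5,6-trimethoxyphenyl]-3-(2,4,6-trihydroxy-3-methoxyphenyl)propane-1,3-dione | COc1c(O)cc(O)c(C(=O)CC(=O)c2c(OCc3ccccc3)cc(OC)c(OC)c2OC)c1O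
A2 | alternative 1 | methyl {6-[2-(2-benzyloxy-4,5,6-trimethoxyphenyl)-2-oxoethyl]-3-methoxy-4-oxo-4H-pyran-2-yl}acetate | COC(=O)Cc1oc(CC(=O)c2c(OCc3ccccc3)cc(OC)c(OC)c2OC)cc(=O)c1OC
A3 | alternative 2 | 5,6,7-trimethoxy-2-(methoxyethynyl)-4H-chromen-4-one | COC#Cc1cc(=O)c2c(OC)c(OC)c(OC)cc2o1
A4 | alternative 2 | pentacarbonyl[methoxy(1-methoxyethenyl)carbene]chromium, (CO)5Cr=C(OMe)C(OMe)=CH2 | COC(=C)C(OC)=[Cr].[C-]#[O+].[C-]#[O+].[C-]#[O+].[C-]#[O+].[C-]#[O+]
A5 | alternative 2 | 6'-hydroxy-5,6,7,2',3',4'-hexamethoxyflavone | COc1cc(O)c(-c2cc(=O)c3c(OC)c(OC)c(OC)cc3o2)c(OC)c1OC
A6 | alternative 3 | 2-iodo-3,4,5-trimethoxyphenol | COc1cc(O)c(I)c(OC)c1OC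
A7 | alternative 3 | 1-(benzyloxy)-2-ethynyl-3,4,5-trimethoxybenzene | C#Cc1c(OCc2ccccc2)cc(OC)c(OC)c1OC
A8 | alternative 3 | 6'-(benzyloxy)-5,6,7,2',3',4'-hexamethoxyflavone | COc1cc2oc(-c3c(OCc4ccccc4)cc(OC)c(OC)c3OC)cc(=O)c2c(OC)c1OC
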